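The trap is to treat J as the speed knob of these flasks. J enters the first and third steps at first order, so it cancels from the ratio of their rates, and what remains is a path rather than a clock.

| setting | north-east | north-west | south-west | east | south-east |
|---|---|---|---|---|---|
| G | 0.055 M | 0.055 M | 0.055 M | 0.055 M | 0.055 M |
| J | 0.0200 M | 0.0400 M | 0.0800 M | 0.200 M | 0.400 M |
| time | 1.0 h | 1.0 h | 1.0 h | 1.0 h | 1.0 h |

    G + J → G.J, rate k1*[G]^2*[J] (k1 = 12 M⁻² s⁻¹)
    G.J ⇌ Z (K2 = 0.35, k2 = 0.0035 s⁻¹)
    J + G.J → J.G.J (k3 = 0.10 M⁻¹ s⁻¹)

* amount of G.J at the end, in percent of the G charged for north-east, north-west, south-west, east, south-east, in this order
* the course of these numbers from the first flask to the last (falls, then rises / rises, then falls / rises all the way / falls all the way / hardly changes)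

- "hardly changes" means that all values lie within two and a half points (for a concentration: within two and a half percent of the largest)
- run time (north-east): 1.0 h

Write x for the G left as a fraction of its charge, y for G.J plus Z on the same scale. We freeze one thing: Z stays at the ratio 0.35 to G.J. In north-east the relaxation half-life of 0.856 min is shorter than the 0.096 h that the third step needs with J as charged, which speaks for this. The loss of y by the third step over its gain by the first is then B = S·y/(x squared). Here S = 0.112, the selectivity factor: the third rate constant divided by the first constant, the G charge, and one plus the equilibrium constant. J is absent from it.

While B is small, y is close to one minus x. Summing B along that path gives the J lost to the third step, and if north-east uses its 0.0200 M of J to the end, we reckon x near 0.636 with 25.0% as G.J. Pushed beyond small B, where this path is only a rough guide, the same sum has B reach one at x = 0.284, for a J charge of 0.0472 M. So we expect a peak between north-west and south-west.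

One number is not enough. The charge of J picks the stopping point on the path. But in north-east J's half-life of 0.32 min is shorter than the relaxation, so the freeze is rough at first. In east the J charge is more than twice the G charge, so we expect J to outlast G there and the length of the run to count again.

The forecast gave 25%, 41%, 26%, 0.014% and 0.0013%, a course that rises, then falls: “the yield peaks near 0.04 M J and then collapses”.

The flasks give 24.8%, 40.8%, 26.7%, 0.0144% and 0%, a course that rises, then falls, and the row read there turns at 0.049 M of J. We put the end states into B with the same S. North-west ends with G at 36.1% and B under one, at 0.474. South-west ends with G at 9.30% and B over one, at 4.68.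

The rate constants are those of an exercise.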